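- Start with the easy step: solid substrate dissolves into starting material, free enzyme turns that into target, and Wednesday's first reading shows the solid dissolving at 0.0267 h⁻¹ of the charge, with starting material at 5.7 %. I take that pace as the feed into an empty solution.

| flask | solid substrate | second substrate | free enzyme | remark | time |
|---|---|---|---|---|---|
| Wednesday's | 0.15 M | 1 equiv | 8.5 × 10⁻⁴ mol% | run made earlier |  |
| Saturday's | 0.15 M | 4 equiv | 8.5 × 10⁻⁴ mol% | run made earlier |  |
| Monday's | 0.15 M | 2 equiv | 0.0013 mol% | run made earlier |  |
| flask | 0.15 M | 2.00 equiv | 8.5 × 10⁻⁴ mol% |  | 50 h |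

- Wednesday's (time / h: target / %, starting material / %, solid substrate / %): 3.00: 1.9, 5.7, 92.0; 10.0: 8.0, 10.4, 80.7; 20.0: 18.3, 13.1, 71.6; 25.0: 21.6, 13.2, 66.4; 40.0: 34.4, 12.7, 53.3; 48.0: 41.0, 14.4, 44.0
- Saturday's (time / h: target / %, starting material / %, solid substrate / %): 4.00: 2.5, 5.2, 91.1; 6.00: 5.6, 8.7, 87.9; 12.0: 14.8, 8.3, 78.8; 20.0: 22.6, 10.1, 68.0; 30.0: 34.9, 11.7, 55.1; 48.0: 57.9, 10.2, 31.3
- Monday's (time / h: target / %, starting material / %, solid substrate / %): 10.0: 12.5, 4.7, 80.9; 20.0: 28.1, 7.5, 63.7; 30.0: 44.4, 8.3, 47.5; 40.0: 58.0, 11.7, 31.8; 48.0: 70.3, 11.4, 21.0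

(readings scatter by 1 percentage point)

- target at 50 h, in percent of the solid substrate charged
- concentration of starting material in solution at 50 h, in percent of saturation

- as a solid, counted per litre of solution: solid substrate
- what was read earlier has a scatter of 1 percentage point, one standard deviation
- at the start none of the solid substrate is in solution
- starting material is what solid substrate becomes in solution
- starting material means what is dissolved; the solid is not counted in it

- First extreme: the enzyme clears the solution at once. The feed then stays at that pace, and the charge lasts 37.5 h, less than the time asked.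
- Second extreme: the enzyme takes nothing. The solution fills to saturation, and target stays at zero.
- The flask lies between. I assume the feed falls in proportion to the level s, the dissolved fraction of saturation.
- At quasi-steady state, feed equals drain. So define the drain share φ, target rate over empty-solution feed; then s = 1 − φ.
- From 20.0 h to 48.0 h, Wednesday's target climbs 0.00811 h⁻¹. From 20.0 h to 48.0 h, Saturday's climbs 0.0126 h⁻¹.
- The flask's second substrate lies between theirs, so I take the midpoint, 0.0104 h⁻¹. That gives φ = 0.388, so I expect 51.8 % target at 61.2 % of saturation.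
- The forecast, close to mine, says 53 % and 57 %, holding that “the solid still feeds the solution”.
- The flask gives 53.6 % and 60.4 %. It still holds 34.7 % solid substrate at 50.0 h. After 25.0 h, target climbs 0.0109 h⁻¹, so φ is 0.407 against my 0.388, and s = 1 − φ gives 59.3 %.

    starting material + free enzyme ⇌ first complex (K = 240 M⁻¹, k = 4.20 × 10⁵ M⁻¹ h⁻¹)
    solid substrate ⇌ starting material, rate k2*(cs2 - [starting material]) while solid is left; crystals form when [starting material] > cs2 (solubility = 29.0 mM, k = 0.140 h⁻¹)
    second substrate + loaded enzyme ⇌ second complex (K = 3.60 M⁻¹, k = 5.70 × 10⁵ M⁻¹ h⁻¹)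
    second complex → free enzyme + target (k = 6400 h⁻¹)
    free enzyme ⇌ dormant form (K = 0.710, k = 0.0180 h⁻¹)
    first complex → loaded enzyme + first product (k = 6100 h⁻¹)

- Second flask, a neighbour: it has 0.0034 mol% free enzyme, 4.00 times the first flask's loading. At the first flask's level, φ becomes 1.55, above one, so in the neighbour the level must drop and the feed moves towards 0.0267 h⁻¹. The neighbour's charge then needs somewhat over 37.5 h. The computed neighbour gives >99.9 % target at 50.0 h, with 0 % of the solid substrate left, solid or dissolved.

The runs are calculated with made-up constants.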